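(The numbers in the tables are calculated for an exercise.)

Plot ring against substrate left, not against time.

| setting | dawn | noon | spring | flask |
|---|---|---|---|---|
| substrate | 0.050 M | 0.20 M | 0.10 M | 0.10 M |
| activator | 0.18 M (fed, over 3.0 h) | 0.18 M (fed, over 3.0 h) | 0.27 M (fed, over 3.0 h) | 0.180 M (fed, over 3.0 h) |
| remark | run made earlier; the fed solution adds 0.50 times the starting volume | run made earlier; the fed solution adds 0.50 times the starting volume | run made earlier; the fed solution adds 0.50 times the starting volume | the fed solution adds 0.50 times the starting volume |
| time |  |  |  | 15 d |

- dawn (time / d: ring / %, substrate / %): 0.167: 20.2, 70.4; 0.625: 31.0, 27.2; 2.50: 19.5, 9.0; 10.0: 18.2, 8.5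
- noon (time / d: ring / %, substrate / %): 0.167: 11.2, 68.8; 0.625: 20.8, 34.8; 2.50: 22.4, 29.2; 10.0: 22.9, 29.5
- spring (time / d: ring / %, substrate / %): 0.167: 19.0, 56.4; 0.625: 23.8, 15.0; 2.50: 11.9, 5.7; 10.0: 13.0, 3.0

(standard deviation of a reading: 1 percentage point)

- in percentages every species weighs as the substrate in it: one open dimer counts as two
- charges are per starting volume, the dose included; the dosed solution carries all of it
- steps that have been proposed: substrate + activator -> activated form; activated form -> ring; substrate + activated form -> open dimer; activator + ring -> over-reaction product; activator -> decomposed reagent

- the best time, 15 d at the latest, for ring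
- the amount of ring, in percent of the substrate charged, at that time

In the proposed steps, substrate and ring are attacked by the same activator, each first order in it. So at one substrate charge c(activator) cancels, and ring follows nearly one curve against substrate left. Per unit of substrate lost, ring gains s, its share of the activated form, and loses ρ·c(ring)/c(substrate), where ρ is the selectivity factor of ring against substrate.

Spring has the flask's substrate charge. Its two readings from 0.625 d to 2.50 d, with making neglected, give ρ ≈ 0.716. With s held fixed, the integrated curve peaks at ρ raised to one over (one minus ρ), which is 30.8%: the crossing fraction, the substrate left at which loss overtakes making. Spring's reading at 0.625 d then gives s ≈ 0.631, and the height at the crossing, s times the fraction over ρ, is 27.2%.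

The flask's substrate charge, 0.100 M, is the geometric mean of dawn's and noon's. The same mean of their substrate at 0.625 d is 30.8%, so the flask should reach the crossing about then.

The weak link is whether the activator lasts that far. The same mean of their last readings puts the flask's stall at 15.8%, lower than the crossing fraction, so the flask should pass it. This reckoning commits to 27.2% near 0.625 d.

The forecast, reasoning that “ring against substrate left should follow nearly the same curve”, says 26.5% at 0.6 d.

The flask gives 27.3% at 0.629 d, with 29.8% substrate left. The forecast held.

    substrate + activator → activated form (k = 0.0180 /M/min)
    activated form → ring (k = 0.0870 /min)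
    substrate + activated form → open dimer (k = 0.490 /M/min)
    activator + ring → over-reaction product (k = 0.0180 /M/min)
    activator → decomposed reagent (k = 5.30 × 10⁻⁴ /min)

The step activator + ring has the largest single effect on the flask's peak: the flask run without it reaches 66.6% instead of 27.3%. Take a neighbour with 0.11 M of activator and the same substrate charge: its crossing fraction, as read from spring, stays 30.8%, so a stop above that should leave ring ending at its best, near 27.2%. That neighbour stops at 34% substrate, higher than the crossing fraction, and its ring ends at 27.2%, with a best of 27.2%.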